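**Overview**

- Retrosynthetic cuts: the C7–H bond (C7 carbinol back to a ring A aryl ketone, with the C9 alcohol back to an ethyl ester); the C8–O4' aryl ether bond (back to a ring A α-diazo β-keto ester and a ring B phenol); the C1'–C7' bond (back to an aryl Grignard reagent and (S)-benzyl glycidyl ether); and the C8–C9 bond (back to acetosyringone and diethyl carbonate).
- Forward order: the ring B side chain is attached first by epoxide opening, ring A is built up to the diazo keto ester, and the halves are joined at C8–O4' by rhodium carbene O–H insertion. The C7/C8 pair is then set, the ester is reduced and the three benzyl ethers are removed. No ring is formed at any stage.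
- Enabling feature: C8, the carbon bearing the ring B aryloxy group, lies between C7 and C9. With C7 as the ring A aryl ketone and C9 as an ester, the C8–H is a 1,3-dicarbonyl α-hydrogen and epimerises freely, so one catalyst-controlled reduction at C7 can fix C7 and C8 together.
- Stereochemistry: C8' (S) is bought with (S)-benzyl glycidyl ether and never touched. C7 (S) and C8 (S in the target) arise together in the transfer hydrogenation with dynamic kinetic resolution under RuCl(p-cymene)[(R,R)-TsDPEN] (divalent ruthenium).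

Key step: step 9

Remark: lignan numbering is used (ring A = the 4-hydroxy-3,5-dimethoxyphenyl ring on C7, with chain C7–C8–C9; ring B = the 2,6-dimethoxyphenoxy ring with ether oxygen O4' and side chain C7'–C9'). Acetosyringone, 4-bromo-2,6-dimethoxyphenol and (S)-benzyl glycidyl ether are assumed to be commercial.

**Route**

Step 1
Reactants: 1 acetosyringone (4'-hydroxy-3',5'-dimethoxyacetophenone)
Product: 2 4'-(benzyloxy)-3',5'-dimethoxyacetophenone
Conditions: BnBr, K2CO3, DMF, 60 °C
Reagents that add atoms: benzyl bromide, BrCc1ccccc1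
Why: Williamson etherification of the phenoxide; benzyl is chosen because it survives every later step and leaves at the end together with the side-chain benzyl ethers.

Step 2
Reactants: 2 4'-(benzyloxy)-3',5'-dimethoxyacetophenone
Product: 3 ethyl 3-[4-(benzyloxy)-3,5-dimethoxyphenyl]-3-oxopropanoate
Conditions: NaH, (EtO)2CO, THF, reflux; then 1 M HCl, 0 °C
Reagents that add atoms: diethyl carbonate, CCOC(=O)OCC
Why: Crossed Claisen condensation of the methyl ketone enolate with the non-enolisable carbonate adds C9 as the ester and is driven by deprotonation of the β-keto ester formed.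

Step 3
Reactants: 3 ethyl 3-[4-(benzyloxy)-3,5-dimethoxyphenyl]-3-oxopropanoate
Product: 4 ethyl 3-[4-(benzyloxy)-3,5-dimethoxyphenyl]-2-diazo-3-oxopropanoate
Conditions: 4-AcNHC6H4SO2N3, Et3N, MeCN, 0 °C to rt
Reagents that add atoms: 4-acetamidobenzenesulfonyl azide, CC(=O)Nc1ccc(cc1)S(=O)(=O)N=[N+]=[N-]
Why: Regitz diazo transfer to the doubly activated C8 methylene proceeds under mild amine base and leaves an easily removed sulfonamide.

Step 4
Reactants: 5 4-bromo-2,6-dimethoxyphenol
Product: 6 5-bromo-1,3-dimethoxy-2-(methoxymethoxy)benzene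
Conditions: NaH, MOMCl, THF–DMF, 0 °C to rt
Reagents that add atoms: chloromethyl methyl ether, COCCl
Why: O-alkylation of the sodium phenoxide (Williamson type) masks the acidic OH for the Grignard and alkoxide steps with a group that acid later removes without touching benzyl ethers.

Step 5
Reactants: 6 5-bromo-1,3-dimethoxy-2-(methoxymethoxy)benzene; 7 (S)-benzyl glycidyl ether
Product: 9 (2S)-1-(benzyloxy)-3-[3,5-dimethoxy-4-(methoxymethoxy)phenyl]propan-2-ol, via arylmagnesium bromide 8 (not isolated)
Conditions: Mg turnings, 1,2-dibromoethane (cat.), THF, reflux; then CuI (10 mol %), 7, THF, −30 to 0 °C; aq NH4Cl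
Reagents that add atoms: magnesium, [Mg] (kept only in 8)
Why: Grignard formation followed by CuI-catalysed (monovalent copper) SN2 opening of the terminal epoxide at its unsubstituted CH2 carbon forms the C1'–C7' bond, and the stereocentre (future C8') is not a reacting atom, so its S configuration is carried over.

Step 6
Reactants: 9 (2S)-1-(benzyloxy)-3-[3,5-dimethoxy-4-(methoxymethoxy)phenyl]propan-2-ol
Product: 10 5-[(2S)-2,3-bis(benzyloxy)propyl]-1,3-dimethoxy-2-(methoxymethoxy)benzene
Conditions: NaH, BnBr, tetrabutylammonium iodide (cat.), THF–DMF, 0 °C to rt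
Reagents that add atoms: benzyl bromide, BrCc1ccccc1
Why: Williamson benzylation of the secondary alkoxide touches only the O–H bond, so C8' keeps its configuration.

Step 7
Reactants: 10 5-[(2S)-2,3-bis(benzyloxy)propyl]-1,3-dimethoxy-2-(methoxymethoxy)benzene
Product: 11 4-[(2S)-2,3-bis(benzyloxy)propyl]-2,6-dimethoxyphenol
Conditions: HCl (2 M) in MeOH–THF, 40 °C
Reagents that add atoms: none
Why: Acid-catalysed acetal exchange with methanol frees the phenol, while alkyl benzyl ethers are stable to dilute acid.

Step 8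
Reactants: 4 ethyl 3-[4-(benzyloxy)-3,5-dimethoxyphenyl]-2-diazo-3-oxopropanoate; 11 4-[(2S)-2,3-bis(benzyloxy)propyl]-2,6-dimethoxyphenol
Product: 12 ethyl (2RS)-3-[4-(benzyloxy)-3,5-dimethoxyphenyl]-2-{4-[(2S)-2,3-bis(benzyloxy)propyl]-2,6-dimethoxyphenoxy}-3-oxopropanoate (both C8 epimers)
Conditions: Rh2(OAc)4 (2 mol %), toluene, 80 °C, slow addition of 4
Reagents that add atoms: none
Why: Rh2(OAc)4 (divalent rhodium) turns the acceptor/acceptor diazo compound into an electrophilic carbenoid that the phenol oxygen captures (oxonium ylide, then proton shift), the known carbene O–H insertion route to α-aryloxy β-keto esters; C8 forms without control, which is harmless because it epimerises in the next step.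

Step 9
Reactants: 12 ethyl (2RS)-3-[4-(benzyloxy)-3,5-dimethoxyphenyl]-2-{4-[(2S)-2,3-bis(benzyloxy)propyl]-2,6-dimethoxyphenoxy}-3-oxopropanoate
Product: 13 ethyl (2R,3S)-3-[4-(benzyloxy)-3,5-dimethoxyphenyl]-2-{4-[(2S)-2,3-bis(benzyloxy)propyl]-2,6-dimethoxyphenoxy}-3-hydroxypropanoate
Conditions: RuCl(p-cymene)[(R,R)-TsDPEN] (2 mol %), HCO2H/Et3N (5:2), CH2Cl2, 30 °C
Reagents that add atoms: none
Why: Formate converts the precatalyst into the ruthenium hydride (divalent ruthenium), which passes its hydride to the C7 carbonyl carbon and the ligand N–H proton to the carbonyl oxygen through an outer-sphere six-membered transition state without chelation of the substrate, while the C8–H flanked by ketone and ester lets the two C8 epimers of 12 interconvert via the enol in the HCO2H/Et3N medium faster than either is reduced. The closest known reaction type is the Noyori asymmetric transfer hydrogenation with dynamic kinetic resolution of α-alkoxy and α-aryloxy β-keto esters, which gives syn products. No ring is closed and no skeletal bond is formed; only the C7–H and O–H bonds are made. C7 (S) is controlled by the catalyst: the CH/π contact between ring A and the p-cymene ligand fixes the orientation of the aryl ketone, so the (R,R) ligand delivers hydride to the face that corresponds to (R)-1-phenylethanol, which reads S here because C8 outranks ring A. C8 (R in the ester, the later 8S) is fixed in the same event, because the epimer that can place its C8–OAr bond anti to the incoming hydride (polar Felkin–Anh arrangement with the aryloxy group as the large substituent) is reduced faster and is replenished by epimerisation, which leads to the syn (threo) pair. The step needs facial selectivity at C7, syn diastereoselectivity and epimerisation that outpaces reduction; these should be secured by the aryl ketone itself, the bulky 2,6-dimethoxyaryloxy group, the doubly activated C8–H and the benzyl-capped 4-oxygen of ring A that keeps the ketone electrophilic, while the remote C8' centre has no influence.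

Step 10
Reactants: 13 ethyl (2R,3S)-3-[4-(benzyloxy)-3,5-dimethoxyphenyl]-2-{4-[(2S)-2,3-bis(benzyloxy)propyl]-2,6-dimethoxyphenoxy}-3-hydroxypropanoate
Product: 14 (1S,2S)-1-[4-(benzyloxy)-3,5-dimethoxyphenyl]-2-{4-[(2S)-2,3-bis(benzyloxy)propyl]-2,6-dimethoxyphenoxy}propane-1,3-diol
Conditions: LiBH4, THF, 0 °C to rt; aq NH4Cl
Reagents that add atoms: none
Why: LiBH4 reduces the α-aryloxy ester chemoselectively to the C9 primary alcohol and leaves benzyl and aryl ethers alone; no stereocentre reacts, and the C8 descriptor changes from R to S only because CH2OH ranks below C7.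

Step 11
Reactants: 14 (1S,2S)-1-[4-(benzyloxy)-3,5-dimethoxyphenyl]-2-{4-[(2S)-2,3-bis(benzyloxy)propyl]-2,6-dimethoxyphenoxy}propane-1,3-diol
Product: 15 (1S,2S)-2-{4-[(2S)-2,3-dihydroxypropyl]-2,6-dimethoxyphenoxy}-1-(4-hydroxy-3,5-dimethoxyphenyl)propane-1,3-diol (target CNP0229130.2; 7S,8S,8'S)
Conditions: H2 (1 atm), 10% Pd/C, EtOAc–EtOH, rt
Reagents that add atoms: none
Why: Heterogeneous hydrogenolysis cleaves the aryl benzyl ether and the two alkyl benzyl ethers; the neutral, non-acidic medium should keep the C7 benzylic hydroxyl from ionising, and no stereocentre is touched.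

**Compound list**

1 | acetosyringone | CC(=O)c1cc(OC)c(O)c(OC)c1 | starting material
2 | 4'-(benzyloxy)-3',5'-dimethoxyacetophenone | CC(=O)c1cc(OC)c(OCc2ccccc2)c(OC)c1 | intermediate
3 | ethyl 3-[4-(benzyloxy)-3,5-dimethoxyphenyl]-3-oxopropanoate | CCOC(=O)CC(=O)c1cc(OC)c(OCc2ccccc2)c(OC)c1 | intermediate
4 | ethyl 3-[4-(benzyloxy)-3,5-dimethoxyphenyl]-2-diazo-3-oxopropanoate | CCOC(=O)C(=[N+]=[N-])C(=O)c1cc(OC)c(OCc2ccccc2)c(OC)c1 | intermediate
5 | 4-bromo-2,6-dimethoxyphenol | COc1cc(Br)cc(OC)c1O | starting material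
6 | 5-bromo-1,3-dimethoxy-2-(methoxymethoxy)benzene | COCOc1c(OC)cc(Br)cc1OC | intermediate
7 | (S)-benzyl glycidyl ether, (2S)-2-[(benzyloxy)methyl]oxirane | C1[C@H](O1)COCc1ccccc1 | starting material
8 | [3,5-dimethoxy-4-(methoxymethoxy)phenyl]magnesium bromide | COCOc1c(OC)cc([Mg]Br)cc1OC | intermediate (not isolated)
9 | (2S)-1-(benzyloxy)-3-[3,5-dimethoxy-4-(methoxymethoxy)phenyl]propan-2-ol | COCOc1c(OC)cc(C[C@H](O)COCc2ccccc2)cc1OC | intermediate
10 | 5-[(2S)-2,3-bis(benzyloxy)propyl]-1,3-dimethoxy-2-(methoxymethoxy)benzene | COCOc1c(OC)cc(C[C@H](OCc2ccccc2)COCc2ccccc2)cc1OC | intermediate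
11 | 4-[(2S)-2,3-bis(benzyloxy)propyl]-2,6-dimethoxyphenol | Oc1c(OC)cc(C[C@H](OCc2ccccc2)COCc2ccccc2)cc1OC | intermediate
12 | ethyl (2RS)-3-[4-(benzyloxy)-3,5-dimethoxyphenyl]-2-{4-[(2S)-2,3-bis(benzyloxy)propyl]-2,6-dimethoxyphenoxy}-3-oxopropanoate | CCOC(=O)C(Oc1c(OC)cc(C[C@H](OCc2ccccc2)COCc2ccccc2)cc1OC)C(=O)c1cc(OC)c(OCc2ccccc2)c(OC)c1 | intermediate
13 | ethyl (2R,3S)-3-[4-(benzyloxy)-3,5-dimethoxyphenyl]-2-{4-[(2S)-2,3-bis(benzyloxy)propyl]-2,6-dimethoxyphenoxy}-3-hydroxypropanoate | COc1cc([C@H](O)[C@H](C(=O)OCC)Oc2c(OC)cc(C[C@H](OCc3ccccc3)COCc3ccccc3)cc2OC)cc(OC)c1OCc1ccccc1 | intermediate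
14 | (1S,2S)-1-[4-(benzyloxy)-3,5-dimethoxyphenyl]-2-{4-[(2S)-2,3-bis(benzyloxy)propyl]-2,6-dimethoxyphenoxy}propane-1,3-diol | COc1cc([C@H](O)[C@H](CO)Oc2c(OC)cc(C[C@H](OCc3ccccc3)COCc3ccccc3)cc2OC)cc(OC)c1OCc1ccccc1 | intermediate
15 | (1S,2S)-2-{4-[(2S)-2,3-dihydroxypropyl]-2,6-dimethoxyphenoxy}-1-(4-hydroxy-3,5-dimethoxyphenyl)propane-1,3-diol | COc1cc([C@H](O)[C@H](CO)Oc2c(OC)cc(C[C@H](O)CO)cc2OC)cc(OC)c1O | target

**Step count and risks**

Total: 11 steps. Longest linear sequence: 8 steps (steps 4 to 11, from 5); the ring A arm adds 3 steps (1 to 3) before the union in step 8.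

Steps most likely to fail:

1. Step 9. Reduction may outrun C8 epimerisation, or the Felkin–Anh preference may be eroded by the bulky aryloxy group, so that the syn selectivity is insufficient; hydride transfer to the hindered, electron-rich ketone may also be slow. The fallback replaces the reduction by an auxiliary-controlled aldol reaction; it sets out from 11 and returns to the route at 14, bypassing steps 8 to 10.
   - Phenol 11 is O-alkylated with bromoacetic acid (NaH, THF–DMF) to {4-[(2S)-2,3-bis(benzyloxy)propyl]-2,6-dimethoxyphenoxy}acetic acid F1.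
   - Pivaloyl chloride and Et3N (THF, −20 °C) convert it into the mixed pivalic anhydride F2, which acylates (R)-4-benzyl-1,3-oxazolidin-2-one (LiCl, Et3N) to the aryloxyacetyl imide F3.
   - Bu2BOTf and i-Pr2NEt (CH2Cl2, 0 °C) give the Z dibutylboron enolate F4.
   - F4 adds to commercial 4-(benzyloxy)-3,5-dimethoxybenzaldehyde at −78 °C through the chair transition state of the Evans syn aldol reaction and, after H2O2 work-up, should give the (2R,3S) syn aldol adduct F5.
   - LiBH4 (THF–H2O, 0 °C) removes the auxiliary reductively and delivers diol 14.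

2. Step 8. The rhodium carbenoid may be diverted from the hindered, di-ortho-substituted phenol O–H by Wolff rearrangement, attack on the electron-rich rings or on benzyl ether oxygens, or carbene dimerisation. The fallback uses polar displacement instead of carbene chemistry; it sets out from 3 and rejoins at 12. Keto ester 3 is brominated at C8 with N-bromosuccinimide (NH4OAc cat., Et2O, rt) to the α-bromo β-keto ester F6, and the potassium phenoxide of 11 (K2CO3, acetone, rt) displaces bromide to give 12.

3. Step 11. The benzylic C7–O bond may be hydrogenolysed once the para phenol is unmasked, in competition with slow cleavage of the two alkyl benzyl ethers, the secondary one at C8' being the slowest. The fallback changes the side-chain protection so that the last hydrogenolysis only has to cleave the fast-reacting aryl benzyl ether; it sets out from 11 and returns at 15.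
   - 11 is debenzylated (H2, Pd/C, EtOAc–MeOH; no benzylic oxygen is present at this stage) to (2S)-3-(4-hydroxy-3,5-dimethoxyphenyl)propane-1,2-diol F7.
   - F7 is peracetylated (Ac2O, pyridine, DMAP) to the triacetate F8, and the aryl acetate alone is removed by aminolysis with pyrrolidine (CH2Cl2, 0 °C) to the phenol diacetate F9.
   - O–H insertion with 4 under the conditions of step 8 gives the diacetate keto ester F10, and transfer hydrogenation under the conditions of step 9 gives the syn hydroxy ester F11.
   - Excess LiBH4 (THF) reduces the ethyl ester and both acetates in one operation to the mono-benzyl tetraol F12.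
   - A short hydrogenolysis (H2, Pd/C, EtOAc) of the single aryl benzyl ether then gives 15.

**Further compounds**

F1 | step 9 | {4-[(2S)-2,3-bis(benzyloxy)propyl]-2,6-dimethoxyphenoxy}acetic acid | OC(=O)COc1c(OC)cc(C[C@H](OCc2ccccc2)COCc2ccccc2)cc1OC
F2 | step 9 | mixed anhydride of F1 with pivalic acid | CC(C)(C)C(=O)OC(=O)COc1c(OC)cc(C[C@H](OCc2ccccc2)COCc2ccccc2)cc1OC
F3 | step 9 | (4R)-4-benzyl-3-({4-[(2S)-2,3-bis(benzyloxy)propyl]-2,6-dimethoxyphenoxy}acetyl)-1,3-oxazolidin-2-one | O=C1OC[C@@H](Cc2ccccc2)N1C(=O)COc1c(OC)cc(C[C@H](OCc2ccccc2)COCc2ccccc2)cc1OC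
F4 | step 9 | Z dibutylboron enolate of F3 | CCCCB(CCCC)O/C(=C\Oc1c(OC)cc(C[C@H](OCc2ccccc2)COCc2ccccc2)cc1OC)N1[C@H](Cc2ccccc2)COC1=O
F5 | step 9 | (4R)-4-benzyl-3-[(2R,3S)-3-[4-(benzyloxy)-3,5-dimethoxyphenyl]-2-{4-[(2S)-2,3-bis(benzyloxy)propyl]-2,6-dimethoxyphenoxy}-3-hydroxypropanoyl]-1,3-oxazolidin-2-one | O=C1OC[C@@H](Cc2ccccc2)N1C(=O)[C@H](Oc1c(OC)cc(C[C@H](OCc2ccccc2)COCc2ccccc2)cc1OC)[C@@H](O)c1cc(OC)c(OCc2ccccc2)c(OC)c1
F6 | step 8 | ethyl 3-[4-(benzyloxy)-3,5-dimethoxyphenyl]-2-bromo-3-oxopropanoate (racemic) | CCOC(=O)C(Br)C(=O)c1cc(OC)c(OCc2ccccc2)c(OC)c1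
F7 | step 11 | (2S)-3-(4-hydroxy-3,5-dimethoxyphenyl)propane-1,2-diol | COc1cc(C[C@H](O)CO)cc(OC)c1O
F8 | step 11 | (2S)-3-(4-acetoxy-3,5-dimethoxyphenyl)propane-1,2-diyl diacetate | COc1cc(C[C@H](OC(C)=O)COC(C)=O)cc(OC)c1OC(C)=O
F9 | step 11 | (2S)-3-(4-hydroxy-3,5-dimethoxyphenyl)propane-1,2-diyl diacetate | COc1cc(C[C@H](OC(C)=O)COC(C)=O)cc(OC)c1O
F10 | step 11 | ethyl (2RS)-3-[4-(benzyloxy)-3,5-dimethoxyphenyl]-2-{4-[(2S)-2,3-diacetoxypropyl]-2,6-dimethoxyphenoxy}-3-oxopropanoate | CCOC(=O)C(Oc1c(OC)cc(C[C@H](OC(C)=O)COC(C)=O)cc1OC)C(=O)c1cc(OC)c(OCc2ccccc2)c(OC)c1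
F11 | step 11 | ethyl (2R,3S)-3-[4-(benzyloxy)-3,5-dimethoxyphenyl]-2-{4-[(2S)-2,3-diacetoxypropyl]-2,6-dimethoxyphenoxy}-3-hydroxypropanoate | COc1cc([C@H](O)[C@H](C(=O)OCC)Oc2c(OC)cc(C[C@H](OC(C)=O)COC(C)=O)cc2OC)cc(OC)c1OCc1ccccc1
F12 | step 11 | (1S,2S)-1-[4-(benzyloxy)-3,5-dimethoxyphenyl]-2-{4-[(2S)-2,3-dihydroxypropyl]-2,6-dimethoxyphenoxy}propane-1,3-diol | COc1cc([C@H](O)[C@H](CO)Oc2c(OC)cc(C[C@H](O)CO)cc2OC)cc(OC)c1OCc1ccccc1
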